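## Retrosynthetic overview

1. The target comes from its 8-O-methyl ether by chelation-controlled demethylation with BCl3, the side-chain ketone being unmasked just before.
2. The lactone (ring B, the last ring made; benzene ring A is bought) comes from Pd-catalysed carbonylative lactonisation of an ortho-bromoaryl secondary alcohol, brominated with NBS.
3. The C3–C1' bond is cut: CuI-catalysed opening of (S)-2-(3,5-dimethoxybenzyl)oxirane by a ten-carbon Grignard reagent whose ketone is masked as a dioxolane.
4. The oxirane comes from the (S)-chlorohydrin, made by ketoreductase reduction of the achiral chloromethyl ketone, which is built from 3,5-dimethoxyphenylacetic acid.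
5. The Grignard precursor comes from 6-bromohexanoyl chloride and n-BuMgCl. Ring order: dioxolane (temporary), oxirane (temporary), lactone ring B.

Assumption: all building blocks and reagents are catalogue chemicals, and the ketoreductase is the best (S)-selective hit of a commercial enzyme panel.

## Route

Step 1
Reactants: 1 3,5-dimethoxyphenylacetic acid
Product: 3 2-(3,5-dimethoxyphenyl)-N-methoxy-N-methylacetamide, via acyl imidazolide 2 (not isolated)
Conditions: CDI (1.1 equiv), CH2Cl2, rt, 1 h; then MeNH(OMe)·HCl (1.2 equiv), rt, 12 h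
Reagents that add atoms: N,O-dimethylhydroxylamine hydrochloride, CNOC.Cl
Why: CDI activates the acid as the acyl imidazolide, which the hydroxylamine acylates cleanly (amide coupling to a Weinreb amide); no stereocentre is involved.

Step 2
Reactants: 3 2-(3,5-dimethoxyphenyl)-N-methoxy-N-methylacetamide
Product: 5 1-chloro-3-(3,5-dimethoxyphenyl)propan-2-one, via lithium hemiaminal chelate 4 (not isolated)
Conditions: ICH2Cl (1.5 equiv), MeLi·LiBr (1.4 equiv, added slowly), THF, −78 °C, 1 h; then cold 1 M HCl
Reagents that add atoms: chloroiodomethane, ClCI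
Why: Chloromethyllithium, made by iodine–lithium exchange in the presence of the amide, adds once because the chelated tetrahedral adduct survives until the quench (Weinreb ketone synthesis with a carbenoid).

Step 3
Reactants: 5 1-chloro-3-(3,5-dimethoxyphenyl)propan-2-one
Product: 6 (2S)-1-chloro-3-(3,5-dimethoxyphenyl)propan-2-ol
Conditions: ketoreductase (anti-Prelog NADPH-dependent alcohol dehydrogenase, Lactobacillus kefir type, panel hit), NADP+ (0.5 mol %), i-PrOH (15 vol %), MgSO4 (1 mM), K2HPO4/KH2PO4 buffer pH 7.0, 30 °C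
Reagents that add atoms: none
Why: The ketoreductase transfers hydride from NADPH to one face of the prochiral ketone (biocatalytic asymmetric ketone reduction, cofactor recycled with propan-2-ol), binding arylmethyl as the large and CH2Cl as the small group, so the (S)-chlorohydrin forms in ≥99% ee and sets the only stereocentre.

Step 4
Reactants: 6 (2S)-1-chloro-3-(3,5-dimethoxyphenyl)propan-2-ol
Product: 7 (2S)-2-[(3,5-dimethoxyphenyl)methyl]oxirane
Conditions: aq NaOH (2 M, 1.5 equiv), THF, 0 °C → rt
Reagents that add atoms: none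
Why: Intramolecular Williamson etherification closes the oxirane at the CH2Cl carbon, so the carbinol centre is untouched and its configuration is retained.

Step 5
Reactants: 8 6-bromohexanoyl chloride
Product: 9 6-bromo-N-methoxy-N-methylhexanamide
Conditions: MeNH(OMe)·HCl (1.1 equiv), K2CO3 (2.2 equiv), CH2Cl2/H2O, 0 °C → rt
Reagents that add atoms: N,O-dimethylhydroxylamine hydrochloride, CNOC.Cl
Why: Schotten–Baumann acylation of the amine by the acid chloride is fast and leaves the primary bromide alone.

Step 6
Reactants: 9 6-bromo-N-methoxy-N-methylhexanamide; 10 n-butylmagnesium chloride (n-BuMgCl)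
Product: 12 10-bromodecan-5-one, via magnesium hemiaminal chelate 11 (not isolated)
Conditions: n-BuMgCl (1.2 equiv, 2 M in THF), THF, 0 °C, 1 h; then 1 M HCl
Reagents that add atoms: none
Why: Weinreb ketone synthesis: the Grignard reagent adds once to give a stable chelate, and without copper it does not displace the primary bromide at 0 °C.

Step 7
Reactants: 12 10-bromodecan-5-one
Product: 13 2-(5-bromopentyl)-2-butyl-1,3-dioxolane
Conditions: ethylene glycol (3 equiv), p-TsOH·H2O (5 mol %), toluene, reflux, Dean–Stark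
Reagents that add atoms: ethylene glycol, OCCO
Why: Acid-catalysed ketalisation driven by azeotropic water removal masks the ketone so that a Grignard reagent can be made from the bromide.

Step 8
Reactants: 7 (2S)-2-[(3,5-dimethoxyphenyl)methyl]oxirane; 13 2-(5-bromopentyl)-2-butyl-1,3-dioxolane
Product: 15 (2R)-8-(2-butyl-1,3-dioxolan-2-yl)-1-(3,5-dimethoxyphenyl)octan-2-ol, via Grignard reagent 14 (not isolated)
Conditions: 13 (1.5 equiv), Mg turnings, I2 (cat.), THF, 45 °C; then CuI (10 mol %), 7, THF, −30 → 0 °C; sat. aq NH4Cl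
Reagents that add atoms: none
Why: Copper-catalysed SN2 opening of the terminal epoxide by the Grignard reagent occurs at the unsubstituted carbon only, so the stereocentre is untouched (the descriptor changes from S to R by CIP priority alone).

Step 9
Reactants: 15 (2R)-8-(2-butyl-1,3-dioxolan-2-yl)-1-(3,5-dimethoxyphenyl)octan-2-ol
Product: 16 (2R)-1-(2-bromo-3,5-dimethoxyphenyl)-8-(2-butyl-1,3-dioxolan-2-yl)octan-2-ol
Conditions: NBS (1.02 equiv), MeCN, 0 °C, dark
Reagents that add atoms: N-bromosuccinimide, O=C1CCC(=O)N1Br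
Why: Electrophilic aromatic bromination of the 3,5-dimethoxyarene goes to the position para to one methoxy group and ortho to the alkyl chain (the two such positions are equivalent) rather than the hindered site between the methoxy groups.

Step 10
Reactants: 16 (2R)-1-(2-bromo-3,5-dimethoxyphenyl)-8-(2-butyl-1,3-dioxolan-2-yl)octan-2-ol
Product: 17 (3R)-3-[6-(2-butyl-1,3-dioxolan-2-yl)hexyl]-6,8-dimethoxy-3,4-dihydro-1H-isochromen-1-one
Conditions: Pd(OAc)2 (5 mol %), Xantphos (7.5 mol %), CO (1 atm), K2CO3 (2 equiv), 1,4-dioxane, 100 °C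
Reagents that add atoms: carbon monoxide, [C-]#[O+]
Why: Palladium-catalysed carbonylative lactonisation (oxidative addition, CO insertion, capture of the acyl-palladium by the pendant alcohol) closes the six-membered lactone without touching the C–O stereocentre.

Step 11
Reactants: 17 (3R)-3-[6-(2-butyl-1,3-dioxolan-2-yl)hexyl]-6,8-dimethoxy-3,4-dihydro-1H-isochromen-1-one
Product: 18 (3R)-6,8-dimethoxy-3-(7-oxoundecyl)-3,4-dihydro-1H-isochromen-1-one
Conditions: 1 M HCl, THF, rt
Reagents that add atoms: water, O
Why: Acid-catalysed acetal hydrolysis frees the ketone, while the lactone and aryl methyl ethers are stable to dilute acid at room temperature.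

Step 12
Reactants: 18 (3R)-6,8-dimethoxy-3-(7-oxoundecyl)-3,4-dihydro-1H-isochromen-1-one
Product: 20 (3R)-8-hydroxy-6-methoxy-3-(7-oxoundecyl)-3,4-dihydro-1H-isochromen-1-one, via aryloxydichloroborane 19 (not isolated)
Conditions: BCl3 (1 M in CH2Cl2, 3 equiv), CH2Cl2, −78 → 0 °C; then H2O
Reagents that add atoms: none
Why: BCl3 chelated to the lactone carbonyl cleaves only the peri (C8) methyl ether (Lewis-acid ether cleavage), leaving the C6 methoxy group, the ketone and the stereocentre unchanged.

## Compound list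

1 | 3,5-dimethoxyphenylacetic acid | COc1cc(CC(=O)O)cc(OC)c1 | starting material
2 | 2-(3,5-dimethoxyphenyl)-1-(imidazol-1-yl)ethan-1-one (acyl imidazolide) | COc1cc(CC(=O)n2ccnc2)cc(OC)c1 | intermediate (not isolated)
3 | 2-(3,5-dimethoxyphenyl)-N-methoxy-N-methylacetamide | COc1cc(CC(=O)N(C)OC)cc(OC)c1 | intermediate
4 | lithium 1-chloro-3-(3,5-dimethoxyphenyl)-2-[methoxy(methyl)amino]propan-2-olate | COc1cc(CC([O-])(CCl)N(C)OC)cc(OC)c1.[Li+] | intermediate (not isolated)
5 | 1-chloro-3-(3,5-dimethoxyphenyl)propan-2-one | COc1cc(CC(=O)CCl)cc(OC)c1 | intermediate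
6 | (2S)-1-chloro-3-(3,5-dimethoxyphenyl)propan-2-ol | ClC[C@@H](O)Cc1cc(OC)cc(OC)c1 | intermediate
7 | (2S)-2-[(3,5-dimethoxyphenyl)methyl]oxirane | C1O[C@H]1Cc1cc(OC)cc(OC)c1 | intermediate
8 | 6-bromohexanoyl chloride | BrCCCCCC(Cl)=O | starting material
9 | 6-bromo-N-methoxy-N-methylhexanamide | BrCCCCCC(=O)N(C)OC | intermediate
10 | n-butylmagnesium chloride (n-BuMgCl) | CCCC[Mg]Cl | starting material
11 | chloromagnesium 10-bromo-5-[methoxy(methyl)amino]decan-5-olate | CCCCC(CCCCCBr)(O[Mg]Cl)N(C)OC | intermediate (not isolated)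
12 | 10-bromodecan-5-one | CCCCC(=O)CCCCCBr | intermediate
13 | 2-(5-bromopentyl)-2-butyl-1,3-dioxolane | CCCCC1(CCCCCBr)OCCO1 | intermediate
14 | [5-(2-butyl-1,3-dioxolan-2-yl)pentyl]magnesium bromide | CCCCC1(CCCCC[Mg]Br)OCCO1 | intermediate (not isolated)
15 | (2R)-8-(2-butyl-1,3-dioxolan-2-yl)-1-(3,5-dimethoxyphenyl)octan-2-ol | CCCCC1(CCCCCC[C@@H](O)Cc2cc(OC)cc(OC)c2)OCCO1 | intermediate
16 | (2R)-1-(2-bromo-3,5-dimethoxyphenyl)-8-(2-butyl-1,3-dioxolan-2-yl)octan-2-ol | CCCCC1(CCCCCC[C@@H](O)Cc2cc(OC)cc(OC)c2Br)OCCO1 | intermediate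
17 | (3R)-3-[6-(2-butyl-1,3-dioxolan-2-yl)hexyl]-6,8-dimethoxy-3,4-dihydro-1H-isochromen-1-one | CCCCC1(CCCCCC[C@@H]2Cc3cc(OC)cc(OC)c3C(=O)O2)OCCO1 | intermediate
18 | (3R)-6,8-dimethoxy-3-(7-oxoundecyl)-3,4-dihydro-1H-isochromen-1-one | CCCCC(=O)CCCCCC[C@@H]1Cc2cc(OC)cc(OC)c2C(=O)O1 | intermediate
19 | (3R)-8-(dichloroboryloxy)-6-methoxy-3-(7-oxoundecyl)-3,4-dihydro-1H-isochromen-1-one | CCCCC(=O)CCCCCC[C@@H]1Cc2cc(OC)cc(OB(Cl)Cl)c2C(=O)O1 | intermediate (not isolated)
20 | (3R)-8-hydroxy-6-methoxy-3-(7-oxoundecyl)-3,4-dihydro-1H-isochromen-1-one (CNP0318815.1) | CCCCC(=O)CCCCCC[C@@H]1Cc2cc(OC)cc(O)c2C(=O)O1 | target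

## Step count and risks

Total steps: 12. Longest linear sequence: 9 (steps 1, 2, 3, 4, 8, 9, 10, 11, 12); steps 5–7 make the side-chain fragment.

**Step 2 (carbenoid homologation).** The risk is enolisation of the benzylic CH2 or decomposition of chloromethyllithium. The fallback sets out from 1 and comes back at 5. Acid 1 is treated with oxalyl chloride and catalytic DMF in CH2Cl2 to give 3,5-dimethoxyphenylacetyl chloride F1. Trimethylsilyldiazomethane (2 equiv, MeCN/THF, 0 °C) converts it into 1-diazo-3-(3,5-dimethoxyphenyl)propan-2-one F2. Anhydrous HCl (4 M in dioxane, 0 °C) then turns F2 into 5 with loss of nitrogen. This is a diazoketone route in place of carbenoid addition to the Weinreb amide.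

**Step 3 (ketoreductase reduction).** The risk is that no panel enzyme gives the (S)-alcohol in high ee. The fallback sets out from 5 and comes back at 7. NaBH4 in MeOH at 0 °C gives racemic 1-chloro-3-(3,5-dimethoxyphenyl)propan-2-ol F3, and aqueous NaOH closes it to racemic 2-[(3,5-dimethoxyphenyl)methyl]oxirane F4. Hydrolytic kinetic resolution follows, with (S,S)-N,N'-bis(3,5-di-tert-butylsalicylidene)-1,2-cyclohexanediaminocobalt acetate (trivalent cobalt, 0.5 mol %) and H2O (0.55 equiv) at rt. This antipode is chosen as the one expected to hydrolyse the (R)-epoxide to the diol and leave 7 (at most 50%, ≥99% ee); the sense must be confirmed on the first run. This replaces the enzymatic reduction by a small-molecule catalytic resolution.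

**Step 10 (carbonylative lactonisation).** The risk is slow oxidative addition into the hindered, electron-rich aryl bromide. The fallback sets out from 16 and comes back at 18. n-BuLi (2.2 equiv, THF, −78 °C) deprotonates the alcohol and then exchanges bromine for lithium, and CO2 gas carboxylates the aryllithium. Mild acidification gives 2-[(2R)-8-(2-butyl-1,3-dioxolan-2-yl)-2-hydroxyoctyl]-4,6-dimethoxybenzoic acid F5. Stirring F5 in 1 M HCl/THF at rt lactonises it and removes the dioxolane in the same pot, giving 18 directly. This is organolithium carboxylation in place of palladium catalysis, and it bypasses 17.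

Further compounds
F1 | step 2 | 3,5-dimethoxyphenylacetyl chloride | COc1cc(CC(Cl)=O)cc(OC)c1
F2 | step 2 | 1-diazo-3-(3,5-dimethoxyphenyl)propan-2-one | COc1cc(CC(=O)C=[N+]=[N-])cc(OC)c1
F3 | step 3 | racemic 1-chloro-3-(3,5-dimethoxyphenyl)propan-2-ol | ClCC(O)Cc1cc(OC)cc(OC)c1
F4 | step 3 | racemic 2-[(3,5-dimethoxyphenyl)methyl]oxirane | C1OC1Cc1cc(OC)cc(OC)c1
F5 | step 10 | 2-[(2R)-8-(2-butyl-1,3-dioxolan-2-yl)-2-hydroxyoctyl]-4,6-dimethoxybenzoic acid | CCCCC1(CCCCCC[C@@H](O)Cc2cc(OC)cc(OC)c2C(=O)O)OCCO1
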